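The data stem from a simulated flask with constants of no real substance.

Percentages of the charge were what the earlier runs agreed on: at 65 °C the 0.71 M autumn run gave 14.7 % target at 60.0 min and the 1.7 M spring run gave 15.5 %, so I reckoned in percent of the charge and let temperature and time carry the argument.

| flask | starting material | temperature | remark | time |
|---|---|---|---|---|
| autumn | 0.71 M | 65 °C | run made earlier |  |
| dusk | 1.5 M | 76 °C | run made earlier |  |
| spring | 1.7 M | 65 °C | run made earlier |  |
| epsilon | 0.98 M | 80 °C |  | 1.0 h |
| alpha | 2.0 M | 60 °C |  | 3.0 h |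

| run | time / min | target / % | starting material / % |
|---|---|---|---|
| autumn | 12.0 | 3.6 | 11.4 |
| autumn | 25.0 | 7.6 | 1.1 |
| autumn | 40.0 | 11.9 | 0.6 |
| autumn | 50.0 | 13.7 | 0.6 |
| autumn | 60.0 | 14.7 | 0.6 |
| dusk | 2.50 | 2.1 | 23.6 |
| dusk | 8.00 | 9.5 | 1.8 |
| dusk | 15.0 | 15.4 | 0 |
| dusk | 20.0 | 19.5 | 0 |
| dusk | 30.0 | 22.6 | 0 |
| spring | 5.00 | 1.0 | 41.6 |
| spring | 10.0 | 1.7 | 17.4 |
| spring | 15.0 | 3.9 | 6.9 |
| spring | 30.0 | 9.1 | 0.8 |
| spring | 60.0 | 15.5 | 0.5 |

(each reading ± 0.5 percentage points)

- the winner by amount of target, in percent of the starting material charged; "neither" if no more than 2 percentage points parts them (epsilon / alpha / neither)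
- how much target is there at the end, in percent of the starting material charged: epsilon
- how much target is there at the end, in percent of the starting material charged: alpha



In the first instants the starting material moves. The spring run fell to 41.6 % by 5.00 min and the dusk run to 23.6 % by 2.50 min, which I read as first-order constants of 0.175 min⁻¹ and 0.578 min⁻¹, and so an activation energy of 106 kJ mol⁻¹.

In the middle the charge is out of sight: at 15.0 min the spring run showed 6.9 % starting material and 3.9 % target, so 89.2 % stood in an unseen pool. Target grew out of it on a slower clock. Taking the two runs as one curve, spring at 10.0 min and autumn at 25.0 min and 40.0 min are equally spaced, with rises of 5.9 percentage points and then 4.3 points, which I read as a constant of 0.0211 min⁻¹, slower than the fall of the starting material: I took this as the rate-limiting stage on the way to target. I assumed the same activation energy for it, which gives 0.0120 min⁻¹ at 60 °C and 0.105 min⁻¹ at 80 °C. Alpha then keeps 11.6 % and epsilon 0.182 % as the unfinished share, the fraction of the target still to come at the time of reading.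

At the end I reckoned target as its ceiling times one minus that share. The same readings put the ceiling near 23.5 % at 65 °C and 25.8 % at 76 °C. Since my ceiling rose with temperature, I estimated epsilon somewhat above 25.8 % and alpha somewhat below 20.7 %.

The forecast named epsilon, with 28.5 % (24.5 % to 33 %) for epsilon and 17.5 % (14 % to 22 %) for alpha, and said: “The plateau therefore rises with temperature, meaning a competing loss has lower Ea.” Its figure for alpha lay 3.2 points under the 20.7 % I started from.

The flasks gave 27.1 % for epsilon and 17.5 % for alpha, so epsilon won.

    starting material → intermediate A (k = 0.850 min⁻¹, Ea = 103 kJ mol⁻¹)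
    intermediate A → target (k = 0.0290 min⁻¹, Ea = 120 kJ mol⁻¹)
    intermediate A → intermediate B (k = 0.0550 min⁻¹, Ea = 95.0 kJ mol⁻¹)
    intermediate A → side product A (k = 0.0150 min⁻¹, Ea = 101 kJ mol⁻¹)
    intermediate B ⇌ intermediate C (K = 0.460, k = 0.00800 min⁻¹, Ea = 106 kJ mol⁻¹, ΔH = −4.00 kJ mol⁻¹)
    intermediate B → side product B (k = 0.0380 min⁻¹, Ea = 111 kJ mol⁻¹)
    target → over-reaction product (k = 0.00150 min⁻¹, Ea = 110 kJ mol⁻¹)
    (constants at 80 °C)

Target is itself consumed in the flask: in epsilon its half-life by the conversion into over-reaction product alone is 7.7 h, longer than the 1.0 h of reading. Epsilon holds 2.06 % over-reaction product at 1.00 h, beside 27.1 % target. For the same flask as alpha read at 2.0 h, my unfinished share is 23.8 % against alpha's 11.6 %, which scales alpha's target by 0.862 to 15.1 %; the simulation gave 14.9 %.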